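## Retrosynthetic overview

1. Target ⇒ flat 3-O-acylflavylium salt. The C2–H, C3–H and C4–H bonds are made last, so one asymmetric ionic hydrogenation sets both stereocentres. The ester is carried in from the start, so no protected epicatechin is esterified and no O-protecting groups are needed.
2. Flavylium salt ⇒ 2,4,6-trihydroxybenzaldehyde + phenacyl 4-O-methylgallate + PhB(OH)2. C3=C4 (aldol condensation) and O1–C2 (cyclodehydration) close ring C, and the B-ring catechol closes onto boron in the same flask.
3. Phenacyl ester ⇒ 2-chloro-3',4'-dihydroxyacetophenone + 4-O-methylgallic acid (carboxylate SN2).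
4. Ring order: A, B and D are bought. Ring C and a temporary 1,3,2-dioxaborole ring form together in step 2. The dioxaborole is opened again in the work-up of step 3.

Assumption: acid 2 is bought as a catalogue compound, and the (S,S)-catalyst is assigned to the (2R,3R) series by analogy with aryl ketone reduction (aryl group docked under the η6-arene); the antipodal catalyst is equally available if the first run shows the opposite sense.

## Route

Step 1
Reactants: 1 2-chloro-1-(3,4-dihydroxyphenyl)ethan-1-one; 2 3,5-dihydroxy-4-methoxybenzoic acid (4-O-methylgallic acid)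
Product: 4 2-(3,4-dihydroxyphenyl)-2-oxoethyl 3,5-dihydroxy-4-methoxybenzoate, via potassium carboxylate 3 (not isolated)
Conditions: KHCO3 (1.0 equiv), DMF, 50 °C, N2
Reagents that add atoms: none
Why: Phenacyl ester formation by SN2: bicarbonate deprotonates only the carboxylic acid (pKa about 4) and leaves all phenols (pKa 8 or higher) neutral, so the carboxylate alone displaces chloride from the activated α-chloro ketone, as in the preparation of p-hydroxyphenacyl esters from unprotected halo ketones; no stereocentre is formed.

Step 2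
Reactants: 4 2-(3,4-dihydroxyphenyl)-2-oxoethyl 3,5-dihydroxy-4-methoxybenzoate; 5 2,4,6-trihydroxybenzaldehyde
Product: 8 flavylium boronate triflate [5,7-dihydroxy-3-(3,5-dihydroxy-4-methoxybenzoyloxy)-2-(2-phenyl-1,3,2-benzodioxaborol-5-yl)chromenylium trifluoromethanesulfonate], via ketone boronate 6 (not isolated), via chalcone boronate 7 (not isolated)
Conditions: PhB(OH)2 (1.05 equiv), TfOH (1.5 equiv), dry EtOAc, 0 °C → rt, 24 h; Et2O, filter under N2, dry in vacuo
Reagents that add atoms: phenylboronic acid, OB(O)c1ccccc1; trifluoromethanesulfonic acid, OS(=O)(=O)C(F)(F)F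
Why: Robinson flavylium synthesis run together with a boronic ester condensation: the catechol closes onto boron, the acid-enolised O–CH2–C=O group condenses with the aldehyde, the resulting 2-hydroxychalcone cyclodehydrates to the aromatic pyrylium ring, and precipitation of the doubly ring-closed salt pulls all the dehydration equilibria; no stereocentre is formed.

Step 3
Reactants: 8 flavylium boronate triflate
Product: 12 (−)-epicatechin 3-O-(4-O-methylgallate), via 4H-flavene boronate 9 (not isolated), via flavan-2-ylium triflate 10 (not isolated), via epicatechin ester boronate 11 (not isolated)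
Conditions: [Ru(OTf)((S,S)-TsDPEN)(p-cymene)] (2 mol%), H2 (50 bar), 1,4-dioxane/HFIP 4:1 (0.05 M), 25 °C; then pour into H2O/EtOAc (pH 4–5), Sephadex LH-20
Reagents that add atoms: none
Why: Proposed new method: the Ru–H formed by heterolysis of H2 adds hydride to C4 of 8 to give enol ether 9, the released TfOH protonates C3 to give the 2-aryl oxocarbenium ion 10 whose C3 epimers interconvert through 9 (dynamic kinetic resolution), and the chiral Ru–H then delivers hydride to C2 of the matched enantiomer anti to the 3-acyloxy group (held pseudo-axial by A(1,2) strain with the coplanar aryl group), so C2 (R) is set by the catalyst and C3 (R) follows from the enforced 2,3-cis relationship; the boronate blocks the 4'-OH quinone methide tautomer, Ru chelation and acid-induced C2 epimerisation, and is hydrolysed in the work-up; the closest known reaction types are the cationic Ru–diamine asymmetric hydrogenation of isochromenylium ions and quinolines, the Brønsted-acid-assisted asymmetric hydrogenation of 2,3-disubstituted indoles by dynamic kinetic resolution, and the classical cis-selective catalytic hydrogenation of cyanidin chloride to racemic epicatechin.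

## Compound list

1 | 2-chloro-1-(3,4-dihydroxyphenyl)ethan-1-one | O=C(CCl)c1ccc(O)c(O)c1 | starting material
2 | 3,5-dihydroxy-4-methoxybenzoic acid | COc1c(O)cc(cc1O)C(=O)O | starting material
3 | potassium 3,5-dihydroxy-4-methoxybenzoate (not isolated) | COc1c(O)cc(cc1O)C(=O)[O-].[K+] | intermediate
4 | 2-(3,4-dihydroxyphenyl)-2-oxoethyl 3,5-dihydroxy-4-methoxybenzoate | COc1c(O)cc(cc1O)C(=O)OCC(=O)c1ccc(O)c(O)c1 | intermediate
5 | 2,4,6-trihydroxybenzaldehyde | O=Cc1c(O)cc(O)cc1O | starting material
6 | 2-oxo-2-(2-phenyl-1,3,2-benzodioxaborol-5-yl)ethyl 3,5-dihydroxy-4-methoxybenzoate (not isolated) | COc1c(O)cc(cc1O)C(=O)OCC(=O)c1ccc2OB(Oc2c1)c1ccccc1 | intermediate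
7 | α-acyloxy-2-hydroxychalcone boronate, alkene geometry labile in acid (not isolated) | COc1c(O)cc(cc1O)C(=O)OC(=Cc1c(O)cc(O)cc1O)C(=O)c1ccc2OB(Oc2c1)c1ccccc1 | intermediate
8 | 5,7-dihydroxy-3-(3,5-dihydroxy-4-methoxybenzoyloxy)-2-(2-phenyl-1,3,2-benzodioxaborol-5-yl)chromenylium triflate | COc1c(O)cc(cc1O)C(=O)Oc1cc2c(O)cc(O)cc2[o+]c1-c1ccc2OB(Oc2c1)c1ccccc1.[O-]S(=O)(=O)C(F)(F)F | intermediate
9 | 5,7-dihydroxy-2-(2-phenyl-1,3,2-benzodioxaborol-5-yl)-4H-chromen-3-yl 3,5-dihydroxy-4-methoxybenzoate (not isolated) | COc1c(O)cc(cc1O)C(=O)OC1=C(Oc2cc(O)cc(O)c2C1)c1ccc2OB(Oc2c1)c1ccccc1 | intermediate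
10 | 3-acyloxy-3,4-dihydrochromenylium (flavan-2-ylium) triflate, C3 configurationally labile (not isolated) | COc1c(O)cc(cc1O)C(=O)OC1Cc2c(O)cc(O)cc2[O+]=C1c1ccc2OB(Oc2c1)c1ccccc1.[O-]S(=O)(=O)C(F)(F)F | intermediate
11 | (2R,3R)-5,7-dihydroxy-2-(2-phenyl-1,3,2-benzodioxaborol-5-yl)chroman-3-yl 3,5-dihydroxy-4-methoxybenzoate (not isolated) | COc1c(O)cc(cc1O)C(=O)O[C@@H]1Cc2c(O)cc(O)cc2O[C@@H]1c1ccc2OB(Oc2c1)c1ccccc1 | intermediate
12 | (2R,3R)-2-(3,4-dihydroxyphenyl)-5,7-dihydroxychroman-3-yl 3,5-dihydroxy-4-methoxybenzoate, (−)-epicatechin 3-O-(4-O-methylgallate) | COc1c(O)cc(C(=O)O[C@@H]2Cc3c(O)cc(O)cc3O[C@@H]2c2ccc(O)c(O)c2)cc1O | target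

## Step count and risks

Total step count: 3. Longest linear sequence: 3 (1 → 4 → 8 → 12).

**Step 3 is the most likely to fail.**
- Risks: low ee, hydride capture at the acyloxonium carbon instead of C2, or attack of the product A ring on unreacted 8.
- The fallback sets out from 8 and replaces asymmetric catalysis by resolution.
- Heterogeneous hydrogenation (PtO2, H2 1 atm, EtOAc/AcOH) uses the classical cis selectivity. It gives 11 together with its mirror image, the (2S,3S) ester boronate F3.
- Aqueous work-up then gives 12 together with its enantiomer, (+)-epicatechin 3-O-(4-O-methylgallate) F4.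
- Preparative chiral SFC on an amylose phase removes F4, and the sequence comes back to the route at 12.

**Step 2 is the second most likely to fail.**
- Risks: solvolysis of the enol-type 3-O-ester by the water formed, self-condensation of 5, or incomplete boronate closure.
- The fallback sets out from 4 and 5 and decouples the two ring closures.
- Dry HCl gas in EtOAc at 0 °C precipitates 3-O-(4-O-methylgalloyl)cyanidin chloride F2.
- F2 is then treated with AgOTf (1 equiv) and PhB(OH)2 in dry acetone, filtered and evaporated. This comes back to the route at 8.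

**Step 1 is the third most likely to fail.**
- Risks: competing O-alkylation of the acidic 4'-OH, or catechol oxidation.
- The fallback sets out from 1 and masks the catechol before the ester bond is made.
- Compound 1 and PhB(OH)2 (toluene, Dean–Stark) give the chloro ketone phenylboronate F1.
- F1 is alkylated with pre-dried 3 in acetone. This comes back to the route at 6, which goes into the TfOH condensation with 5 without further boronic acid.

## Further compounds

F1 | step 1 | 2-chloro-1-(2-phenyl-1,3,2-benzodioxaborol-5-yl)ethan-1-one | O=C(CCl)c1ccc2OB(Oc2c1)c1ccccc1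
F2 | step 2 | 3-O-(4-O-methylgalloyl)cyanidin chloride | COc1c(O)cc(cc1O)C(=O)Oc1cc2c(O)cc(O)cc2[o+]c1-c1ccc(O)c(O)c1.[Cl-]
F3 | step 3 | (2S,3S)-5,7-dihydroxy-2-(2-phenyl-1,3,2-benzodioxaborol-5-yl)chroman-3-yl 3,5-dihydroxy-4-methoxybenzoate | COc1c(O)cc(cc1O)C(=O)O[C@H]1Cc2c(O)cc(O)cc2O[C@H]1c1ccc2OB(Oc2c1)c1ccccc1
F4 | step 3 | (2S,3S)-2-(3,4-dihydroxyphenyl)-5,7-dihydroxychroman-3-yl 3,5-dihydroxy-4-methoxybenzoate | COc1c(O)cc(C(=O)O[C@H]2Cc3c(O)cc(O)cc3O[C@H]2c2ccc(O)c(O)c2)cc1O
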